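The hydroxy-methoxy-quinone ring is built last, by ring expansion, and everything rests on cutting it between the carbonyl carbon next to C–OMe and the carbon that carries the decalinylmethyl group. Thermolysis of a 4-siloxy-4-(1-siloxyalkenyl)-2-methoxycyclobutenone opens to a dienylketene and recloses to the fully substituted arene in one operation. The step exploits the fact that the ring atoms C(=O)–C(OMe)=CH–C(O) map onto a squarate-derived four-carbon unit and C(OH)=C(CH2R) onto an enol ether. The precursor comes from an iron-hydride Giese coupling of a 9-methylidene trans-decalin (from Wieland–Miescher ketone) with an acryloylcyclobutenone, which also creates the C9 quaternary centre.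

Key step: step 14

Remark: the decalin carbons are numbered C1–C10 as in drimanes (C4 = methylidene carbon, C5 = ring-fusion CH, C8 = CHMe, C9 = quaternary carbon bearing C11, C10 = methyl-bearing ring-fusion carbon); β is the face of the C10 methyl group. Primed locants are those of the cyclobutenone. Compound 19 is racemic, so 20–22 are pairs of C4' epimers; that centre becomes trigonal in step 14.

Step 1
Reactants: 1 (S)-Wieland–Miescher ketone
Product: 2 enone dithiolane (C3 1,3-dithiolane of 1; C4=C5 alkene and C9 ketone kept)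
Conditions: HSCH2CH2SH, TsOH·H2O (cat.), AcOH, rt
Reagents that add atoms: ethane-1,2-dithiol SCCS
Why: Acid-catalysed thioketalisation should occur only at the conjugated C3 carbonyl, because the C9 ketone is shielded by the adjacent quaternary C10, and the alkene stays at C4=C5.

Step 2
Reactants: 2 enone dithiolane
Product: 3 octalone ((8aS)-8a-methyl-3,4,6,7,8,8a-hexahydronaphthalen-1(2H)-one; C4=C5 alkene; C9 ketone)
Conditions: Raney Ni (W-2), EtOH, reflux
Reagents that add atoms: none
Why: Mozingo-type Raney-nickel desulfurisation replaces both C–S bonds by C–H and so removes the C3 oxygen function without touching the C10 stereocentre.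

Step 3
Reactants: 3 octalone
Product: 5 diol (10β-methyl-trans-decalin-4α,9β-diol; 5α-H), via borane adduct 4 (not isolated)
Conditions: BH3·THF, THF, 0 °C → rt; then NaOH, H2O2, 0 °C → rt
Reagents that add atoms: hydrogen peroxide OO
Why: Hydroboration–oxidation: borane adds syn across C4=C5 from the α face, opposite the angular C10 methyl group, with boron on the less substituted C4, which sets the trans ring fusion (5α-H) and reduces the C9 ketone at the same time.

Step 4
Reactants: 5 diol
Product: 6 dione (10β-methyl-trans-decalin-4,9-dione; 5α-H)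
Conditions: Dess–Martin periodinane, NaHCO3, CH2Cl2, rt
Reagents that add atoms: none
Why: Dess–Martin oxidation converts both secondary alcohols into ketones under non-epimerising conditions, so the 5α-H set in step 3 is kept.

Step 5
Reactants: 6 dione
Product: 7 hydroxysilane ketone (4β-hydroxy-10β-methyl-4α-(trimethylsilylmethyl)-trans-decalin-9-one)
Conditions: Me3SiCH2MgCl, CeCl3, THF, −78 °C; aq NH4Cl
Reagents that add atoms: (trimethylsilyl)methylmagnesium chloride C[Si](C)(C)C[Mg]Cl
Why: The weakly basic organocerium reagent should add only to the less hindered C4 ketone (C9 is neopentyl) by equatorial attack without enolising C5, and the β-hydroxysilane both protects C4 and is the latent methylidene group of a Peterson olefination.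

Step 6
Reactants: 7 hydroxysilane ketone
Product: 10 methylidene ketone (8-methylidene derivative of 7), via Mannich base 8 (not isolated), via ammonium iodide 9 (not isolated)
Conditions: LDA (2.2 equiv), THF, −78 °C; CH2=NMe2+ I−, −78 °C → rt; then MeI, CH2Cl2; aq NaHCO3
Reagents that add atoms: dimethyl(methylidene)ammonium iodide (Eschenmoser's salt) C=[N+](C)C.[I-]
Why: Mannich-type methylenation (aminomethylation, quaternisation, E1cB elimination) can only take place at C8 because C10 is quaternary.

Step 7
Reactants: 10 methylidene ketone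
Product: 11 methyl ketone (8β-methyl derivative of 7; 8α-H)
Conditions: H2 (1 atm), RhCl(PPh3)3 (cat.), benzene, rt
Reagents that add atoms: none
Why: Homogeneous hydrogenation of the exocyclic enone should deliver hydrogen to C8 from the α face, because the β face is screened by the syn-axial C10 methyl group, which places the new methyl group β (axial) under kinetic control.

Step 8
Reactants: 11 methyl ketone
Product: 12 methylidene decalin (8β,10β-dimethyl-9-methylidene-4α-(trimethylsilylmethyl)-trans-decalin-4β-ol)
Conditions: Cp2TiMe2 (excess), toluene/THF, 70 °C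
Reagents that add atoms: dimethyltitanocene [CH3-].[CH3-].[Ti+4].c1cc[cH-]c1.c1cc[cH-]c1
Why: Petasis methylenation with the non-basic titanium methylidene olefinates the hindered, enolisable ketone without epimerising the labile axial C8 methyl group.

Step 9
Reactants: 13 methoxyallene; 14 dimethyl squarate
Product: 17 allenyl cyclobutenone (racemic 4-(tert-butyldimethylsilyloxy)-2,3-dimethoxy-4-(1-methoxypropa-1,2-dienyl)cyclobut-2-en-1-one), via lithioallene 15 (not isolated), via lithium alkoxide 16 (not isolated)
Conditions: n-BuLi, THF, −78 °C; 14, −78 °C; then t-BuMe2SiOTf, −78 → 0 °C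
Reagents that add atoms: tert-butyldimethylsilyl trifluoromethanesulfonate CC(C)(C)[Si](C)(C)OS(=O)(=O)C(F)(F)F
Why: α-Lithiated methoxyallene, an acyl-anion equivalent of acrolein, adds 1,2 to one of the two equivalent carbonyl groups of the squarate, and the tertiary alkoxide is silylated in the same flask.

Step 10
Reactants: 17 allenyl cyclobutenone
Product: 19 acryloyl cyclobutenone (racemic 4-acryloyl-4-(tert-butyldimethylsilyloxy)-2-methoxycyclobut-2-en-1-one), via cyclobutenol 18 (not isolated)
Conditions: NaBH4, CeCl3·7H2O, MeOH, −78 °C; then 1 M HCl, THF, 0 °C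
Reagents that add atoms: water O
Why: Luche 1,2-reduction followed by acid brings about a Stork–Danheiser-type transposition (ionisation of the secondary allylic alcohol, hydrolysis of the vinylogous methyl enol ether at the far carbon) and hydrolysis of the allenyl ether to the vinyl ketone, while the tertiary centre, deactivated by the silyl ether and the new acyl group, should not ionise, so the methoxy group ends up next to the ring carbonyl.

Step 11
Reactants: 12 methylidene decalin; 19 acryloyl cyclobutenone
Product: 20 Giese adduct (8β,9β,10β-trimethyl-4α-(trimethylsilylmethyl)-trans-decalin-4β-ol carrying at C9α a 3-oxopropyl chain whose carbonyl is bonded to C4' of the 4'-silyloxy-2'-methoxycyclobut-2'-en-1'-one; both C4' epimers)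
Conditions: Fe(acac)3, PhSiH3, EtOH/(CH2OH)2, 40 °C, 19 in excess
Reagents that add atoms: none
Why: Giese reaction started by hydrogen-atom transfer from an iron hydride: hydrogen adds to the terminal CH2 of 12 (which becomes the C9 methyl group) and the tertiary C9 radical adds axially to the vinyl ketone from the α face, away from the two axial β-methyl groups on C8 and C10, which sets the quaternary centre with the chain α.

Step 12
Reactants: 20 Giese adduct
Product: 21 methylidene ketone (4-methylidene analogue of 20: C4(OH)(CH2SiMe3) replaced by C4=CH2)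
Conditions: TsOH·H2O (cat.), CH2Cl2, 0 °C
Reagents that add atoms: none
Why: Acid-induced Peterson elimination (anti, β-silyl-stabilised) of the tertiary β-hydroxysilane gives only the exocyclic C4 methylidene.

Step 13
Reactants: 21 methylidene ketone
Product: 22 bis-silyl enol ether ((Z)-tert-butyldimethylsilyl enol ether of 21: C11H2–CH=C(OSi)–C4')
Conditions: t-BuMe2SiOTf, Et3N, CH2Cl2, −78 → 0 °C
Reagents that add atoms: tert-butyldimethylsilyl trifluoromethanesulfonate CC(C)(C)[Si](C)(C)OS(=O)(=O)C(F)(F)F
Why: Soft enolisation of the only enolisable ketone gives the silyl enol ether, turning the acyl group into the 1-siloxyalkenyl group that the ring expansion needs.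

Step 14
Reactants: 22 bis-silyl enol ether
Product: 25 phenol (3,4-bis(tert-butyldimethylsilyloxy)-6-methoxy-2-(decalinylmethyl)phenol), via dienylketene 23 (not isolated), via cyclohexadienone 24 (not isolated)
Conditions: toluene (degassed), 110 °C
Reagents that add atoms: none
Why: Conrotatory 4π electrocyclic opening of the C1'–C4' bond gives a dienylketene in which the siloxy donor on C4' has rotated outward and the siloxyalkenyl group inward; 6π disrotatory electrocyclisation then joins the ketene carbon to the enol-ether carbon that carries C11, and the cyclohexa-2,4-dienone tautomerises to the phenol. The closest known reaction type is the thermal ring expansion of 4-alkenyl-4-oxycyclobut-2-enones to hydroquinone derivatives. The six-membered ring is closed in a 6π electrocyclic mode; the only new stereocentre (the sp3 carbon of 24) is lost on aromatisation and the epimeric C4' of 22 becomes trigonal, so no stereocontrol is needed. The step needs the ketene to form cis to the alkenyl group and not to be trapped otherwise: the outward preference of the oxygen donor secures the first, the absence of any free hydroxyl or carbonyl group near the ketene the second, and a wrongly rotated ketene can only revert to 22. The substitution pattern of the arene (methoxy next to the new phenol carbon, alkyl on its other side) is fixed by the constitution of 22.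

Step 15
Reactants: 25 phenol
Product: 27 target CNP0109104.1, via benzenetriol 26 (not isolated)
Conditions: Bu4NF, THF, air, 0 °C → rt; then AcOH
Reagents that add atoms: none
Why: Fluoride removes both silyl groups and the electron-rich benzene-1,2,4-triol is oxidised by air to the 2-hydroxy-1,4-benzoquinone, the para-related oxygens at the former C1' and C4' becoming the two carbonyl groups.

Compound list
1 | (S)-Wieland–Miescher ketone, (8aS)-8a-methyl-3,4,8,8a-tetrahydronaphthalene-1,6(2H,7H)-dione | O=C1CC[C@@]2(C)C(=C1)CCCC2=O | starting material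
2 | C3 1,3-dithiolane of 1 (C4=C5 alkene, C9 ketone) | S1CCSC12CC[C@@]3(C)C(=C2)CCCC3=O | intermediate
3 | (8aS)-8a-methyl-3,4,6,7,8,8a-hexahydronaphthalen-1(2H)-one | C1CC[C@@]2(C)C(=C1)CCCC2=O | intermediate
4 | 4α-boryl-9β-boryloxy-10β-methyl-trans-decalin | B[C@@H]1CCC[C@@]2(C)[C@H]1CCC[C@@H]2OB | intermediate (not isolated)
5 | 10β-methyl-trans-decalin-4α,9β-diol (5α-H) | O[C@@H]1CCC[C@@]2(C)[C@H]1CCC[C@@H]2O | intermediate
6 | 10β-methyl-trans-decalin-4,9-dione (5α-H) | O=C1CCC[C@@]2(C)[C@H]1CCCC2=O | intermediate
7 | 4β-hydroxy-10β-methyl-4α-(trimethylsilylmethyl)-trans-decalin-9-one | C[Si](C)(C)C[C@]1(O)CCC[C@@]2(C)[C@H]1CCCC2=O | intermediate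
8 | 8-(dimethylaminomethyl) derivative of 7 (Mannich base, C8 epimers) | C[Si](C)(C)C[C@]1(O)CCC[C@@]2(C)[C@H]1CCC(CN(C)C)C2=O | intermediate (not isolated)
9 | 8-(trimethylammoniomethyl) derivative of 7, iodide | C[Si](C)(C)C[C@]1(O)CCC[C@@]2(C)[C@H]1CCC(C[N+](C)(C)C)C2=O.[I-] | intermediate (not isolated)
10 | 4β-hydroxy-10β-methyl-8-methylidene-4α-(trimethylsilylmethyl)-trans-decalin-9-one | C[Si](C)(C)C[C@]1(O)CCC[C@@]2(C)[C@H]1CCC(=C)C2=O | intermediate
11 | 4β-hydroxy-8β,10β-dimethyl-4α-(trimethylsilylmethyl)-trans-decalin-9-one | C[Si](C)(C)C[C@]1(O)CCC[C@@]2(C)[C@H]1CC[C@H](C)C2=O | intermediate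
12 | 8β,10β-dimethyl-9-methylidene-4α-(trimethylsilylmethyl)-trans-decalin-4β-ol | C[Si](C)(C)C[C@]1(O)CCC[C@@]2(C)[C@H]1CC[C@H](C)C2=C | intermediate
13 | methoxyallene (1-methoxypropa-1,2-diene) | COC=C=C | starting material
14 | dimethyl squarate (3,4-dimethoxycyclobut-3-ene-1,2-dione) | COC1=C(OC)C(=O)C1=O | starting material
15 | 1-lithio-1-methoxyallene | [Li]C(OC)=C=C | intermediate (not isolated)
16 | lithium 2,3-dimethoxy-1-(1-methoxypropa-1,2-dienyl)-4-oxocyclobut-2-en-1-olate | COC1=C(OC)C(=O)C1(O[Li])C(OC)=C=C | intermediate (not isolated)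
17 | 4-(tert-butyldimethylsilyloxy)-2,3-dimethoxy-4-(1-methoxypropa-1,2-dienyl)cyclobut-2-en-1-one (racemic) | COC1=C(OC)C(=O)C1(O[Si](C)(C)C(C)(C)C)C(OC)=C=C | intermediate
18 | 4-(tert-butyldimethylsilyloxy)-2,3-dimethoxy-4-(1-methoxypropa-1,2-dienyl)cyclobut-2-en-1-ol (diastereomers) | COC1=C(OC)C(O)C1(O[Si](C)(C)C(C)(C)C)C(OC)=C=C | intermediate (not isolated)
19 | 4-acryloyl-4-(tert-butyldimethylsilyloxy)-2-methoxycyclobut-2-en-1-one (racemic) | O=C1C(OC)=CC1(O[Si](C)(C)C(C)(C)C)C(=O)C=C | intermediate
20 | Giese adduct: 9α-[3-oxo-3-(1'-silyloxy-3'-methoxy-4'-oxocyclobut-2'-enyl)propyl]-8β,9β,10β-trimethyl-4α-(trimethylsilylmethyl)-trans-decalin-4β-ol (epimers at the silyloxy carbon) | C[Si](C)(C)C[C@]1(O)CCC[C@@]2(C)[C@H]1CC[C@H](C)[C@@]2(C)CCC(=O)C3(O[Si](C)(C)C(C)(C)C)C=C(OC)C3=O | intermediate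
21 | 4-methylidene analogue of 20 | C=C1CCC[C@@]2(C)[C@H]1CC[C@H](C)[C@@]2(C)CCC(=O)C3(O[Si](C)(C)C(C)(C)C)C=C(OC)C3=O | intermediate
22 | (Z)-tert-butyldimethylsilyl enol ether of 21 | C=C1CCC[C@@]2(C)[C@H]1CC[C@H](C)[C@@]2(C)C/C=C(\O[Si](C)(C)C(C)(C)C)C3(O[Si](C)(C)C(C)(C)C)C=C(OC)C3=O | intermediate
23 | dienylketene from ring opening of 22 | C=C1CCC[C@@]2(C)[C@H]1CC[C@H](C)[C@@]2(C)CC=C(O[Si](C)(C)C(C)(C)C)C(O[Si](C)(C)C(C)(C)C)=CC(OC)=C=O | intermediate (not isolated)
24 | 6-(decalinylmethyl)-2-methoxy-4,5-bis(silyloxy)cyclohexa-2,4-dien-1-one | C=C1CCC[C@@]2(C)[C@H]1CC[C@H](C)[C@@]2(C)CC3C(O[Si](C)(C)C(C)(C)C)=C(O[Si](C)(C)C(C)(C)C)C=C(OC)C3=O | intermediate (not isolated)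
25 | 3,4-bis(tert-butyldimethylsilyloxy)-6-methoxy-2-(decalinylmethyl)phenol | C=C1CCC[C@@]2(C)[C@H]1CC[C@H](C)[C@@]2(C)Cc3c(O[Si](C)(C)C(C)(C)C)c(O[Si](C)(C)C(C)(C)C)cc(OC)c3O | intermediate
26 | 3-(decalinylmethyl)-5-methoxybenzene-1,2,4-triol | C=C1CCC[C@@]2(C)[C@H]1CC[C@H](C)[C@@]2(C)Cc3c(O)c(O)cc(OC)c3O | intermediate (not isolated)
27 | 2-hydroxy-5-methoxy-3-{[(1R,2S,4aS,8aS)-1,2,8a-trimethyl-5-methylidenedecahydronaphthalen-1-yl]methyl}cyclohexa-2,5-diene-1,4-dione | C=C1CCC[C@@]2(C)[C@H]1CC[C@H](C)[C@@]2(C)CC1=C(O)C(=O)C=C(OC)C1=O | target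

Total step count: 15. Longest linear sequence: 13 steps (steps 1–8 and 11–15); steps 9–10 make the second fragment.

Steps most likely to fail

Step 11 (fragment coupling). Hydrogen-atom transfer to the hindered 1,1-disubstituted alkene may be slower than reduction or oligomerisation of the vinyl ketone, and the strained diketone may be attacked by the alcohol solvent. The fallback sets out from 11 and comes back at 21; it makes the same C9 radical from a tertiary oxalate instead of from the alkene. MeMgBr/CeCl3 adds to the C9 ketone of 11 to give the 4,9-diol F1. KH in THF effects the Peterson elimination at C4 to give the 4-methylidene tertiary alcohol F2. Methyl chlorooxoacetate (Et3N, DMAP) gives the methyl oxalate F3, and CsOH gives the cesium oxalate F4. Visible-light photoredox decarboxylation of F4 (Ir[dF(CF3)ppy]2(dtbbpy)PF6, blue LEDs, DME/DMF, water) in the presence of 19 should generate the tertiary C9 radical, which adds to the vinyl ketone from the α face to give 21.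

Step 10 (reduction and transposition). Ionisation may occur at the silyloxy-bearing carbon instead of the secondary carbinol (transposition in the wrong direction), or the silyl ether may be lost with subsequent ring expansion of the acyl cyclobutanol. The fallback sets out from 14 and comes back at 19; it fixes the regiochemistry with a ketal before the carbon nucleophile is added. LiAlH(Ot-Bu)3 reduces one carbonyl of 14 to give 4-hydroxy-2,3-dimethoxycyclobut-2-enone F5. Acidic methanol (HC(OMe)3, TsOH cat.) converts it by ionisation and methanol capture into 3,4,4-trimethoxycyclobut-2-enone F6. Lithioallene 15 (from 13 and n-BuLi) adds to the only carbonyl of F6 to give the lithium alkoxide F7, which t-BuMe2SiOTf converts into the silyl ether F8. Aqueous oxalic acid in THF hydrolyses the allenyl ether and the dimethyl ketal of F8 to give 19.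

Step 7 (C8 methyl configuration). Hydrogen may be delivered with poor facial selectivity, or the axial C8 methyl group next to the ketone may epimerise before the ketone is methylenated. The fallback sets out from 7 and comes back at 12; it sets C8 by a reductive 1,3-transposition and never passes through an epimerisable ketone. LDA and MeI give the 8-methyl ketone F9 (either C8 epimer). KN(SiMe3)2 and PhNTf2 give the tetrasubstituted enol triflate F10. Stille coupling with Bu3SnCH2OH (Pd(PPh3)4, zerovalent palladium, LiCl) gives the allylic alcohol F11. Mitsunobu reaction with 2-nitrobenzenesulfonylhydrazide (PPh3, DIAD, −30 °C) gives the hydrazide F12, which on warming loses the sulfinic acid to the allylic diazene F13. F13 transfers hydrogen to C8 from the less hindered α face with loss of dinitrogen and gives 12.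

Further compounds
F1 | step 11 | 8β,9,10β-trimethyl-4α-(trimethylsilylmethyl)-trans-decalin-4β,9-diol | C[Si](C)(C)C[C@]1(O)CCC[C@@]2(C)[C@H]1CC[C@H](C)C2(C)O
F2 | step 11 | 8β,9,10β-trimethyl-4-methylidene-trans-decalin-9-ol | C=C1CCC[C@@]2(C)[C@H]1CC[C@H](C)C2(C)O
F3 | step 11 | methyl oxalate of F2 | C=C1CCC[C@@]2(C)[C@H]1CC[C@H](C)C2(C)OC(=O)C(=O)OC
F4 | step 11 | cesium oxalate of F2 | C=C1CCC[C@@]2(C)[C@H]1CC[C@H](C)C2(C)OC(=O)C(=O)[O-].[Cs+]
F5 | step 10 | 4-hydroxy-2,3-dimethoxycyclobut-2-en-1-one | COC1=C(OC)C(=O)C1O
F6 | step 10 | 3,4,4-trimethoxycyclobut-2-en-1-one | COC1=CC(=O)C1(OC)OC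
F7 | step 10 | lithium 3,4,4-trimethoxy-1-(1-methoxypropa-1,2-dienyl)cyclobut-2-en-1-olate | COC1=CC(O[Li])(C(OC)=C=C)C1(OC)OC
F8 | step 10 | tert-butyldimethylsilyl ether of the alcohol of F7 | COC1=CC(O[Si](C)(C)C(C)(C)C)(C(OC)=C=C)C1(OC)OC
F9 | step 7 | 4β-hydroxy-8,10β-dimethyl-4α-(trimethylsilylmethyl)-trans-decalin-9-one | C[Si](C)(C)C[C@]1(O)CCC[C@@]2(C)[C@H]1CCC(C)C2=O
F10 | step 7 | C8=C9 enol triflate of F9 | C[Si](C)(C)C[C@]1(O)CCC[C@@]2(C)[C@H]1CCC(C)=C2OS(=O)(=O)C(F)(F)F
F11 | step 7 | 9-(hydroxymethyl)-8,10β-dimethyl-4α-(trimethylsilylmethyl)-trans-decal-8-en-4β-ol | C[Si](C)(C)C[C@]1(O)CCC[C@@]2(C)[C@H]1CCC(C)=C2CO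
F12 | step 7 | N-allyl-N-(2-nitrobenzenesulfonyl)hydrazine from F11 | C[Si](C)(C)C[C@]1(O)CCC[C@@]2(C)[C@H]1CCC(C)=C2CN(N)S(=O)(=O)c3ccccc3[N+](=O)[O-]
F13 | step 7 | allylic diazene from F12 | C[Si](C)(C)C[C@]1(O)CCC[C@@]2(C)[C@H]1CCC(C)=C2CN=N
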